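The 2,2-dimethyldihydropyran ring (O–CMe2–CH2–CH2 fused to C1–C2 of ring A) is disconnected to a 2,2-dimethyl-2,3-dihydrobenzofuran bearing an iodomethyl group on its benzylic carbon. In the key step a neophyl-type radical 1,2-aryl shift moves the aryl bond from this ring CH to the exocyclic CH2, giving the saturated chroman directly. It exploits the oxygen-bearing carbons C1, C3 (ortho) and C4a (para) around the migrating carbon C2, which stabilise the spiro-cyclohexadienyl radical. The precursor arises from phloracetophenone by Larock allene annulation, which fixes the angular O/C pattern. Iodochromone formation, Suzuki coupling, Ru transfer hydrogenation with dynamic kinetic resolution and acid cyclisation then build the cis-(6aS,11aS)-pterocarpan.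

Key step: step 6

Remark: pterocarpan numbering is used for the target, whose SMILES corresponds to the cis-(6aS,11aS) enantiomer; the racemic C3 centre of the dihydrobenzofurans 6–8 is erased in step 6.

Step 1
Reactants: 1 2,4,6-trihydroxyacetophenone
Product: 2 1-[2,6-dihydroxy-4-(methoxymethoxy)phenyl]ethan-1-one
Conditions: MOMCl (1.05 equiv), i-Pr2NEt, THF, 0 °C
Reagents that add atoms: chloromethyl methyl ether, COCCl
Why: O-alkylation should occur at the 4-OH, the only hydroxyl not hydrogen-bonded to the acetyl group and the most acidic one, leaving the two equivalent chelated phenols free.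

Step 2
Reactants: 2 1-[2,6-dihydroxy-4-(methoxymethoxy)phenyl]ethan-1-one
Product: 3 1-[2,6-dihydroxy-3-iodo-4-(methoxymethoxy)phenyl]ethan-1-one
Conditions: NIS (1.0 equiv), MeCN, 0 °C to rt
Reagents that add atoms: N-iodosuccinimide, O=C1CCC(=O)N1I
Why: Electrophilic aromatic iodination of the strongly activated ring; C3 and C5 are equivalent by symmetry, so one equivalent of reagent should give a single mono-iodide.

Step 3
Reactants: 3 1-[2,6-dihydroxy-3-iodo-4-(methoxymethoxy)phenyl]ethan-1-one; 4 3-methylbuta-1,2-diene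
Product: 5 1-[6-hydroxy-4-(methoxymethoxy)-2,2-dimethyl-3-methylidene-2,3-dihydro-1-benzofuran-7-yl]ethan-1-one
Conditions: Pd(OAc)2 (5 mol %), PPh3 (5 mol %), n-Bu4NCl, K2CO3, DMF, 80 °C, sealed tube
Reagents that add atoms: none
Why: Larock heteroannulation of a 1,2-diene: aryl-Pd adds to the central allene carbon and the π-allyl is closed at its dimethyl-substituted terminus by the only ortho phenoxide (the 4-O is MOM-blocked), which fixes the ring oxygen next to the acetyl-bearing carbon.

Step 4
Reactants: 5 1-[6-hydroxy-4-(methoxymethoxy)-2,2-dimethyl-3-methylidene-2,3-dihydro-1-benzofuran-7-yl]ethan-1-one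
Product: 7 1-[6-hydroxy-3-(hydroxymethyl)-4-(methoxymethoxy)-2,2-dimethyl-2,3-dihydro-1-benzofuran-7-yl]ethan-1-one (racemic), via primary pinacol boronate 6 (not isolated)
Conditions: [Ir(cod)Cl]2 (2.5 mol %), dppe (5 mol %), HBpin (2.5 equiv), THF, rt; then NaBO3·4H2O, THF/H2O, rt
Reagents that add atoms: pinacolborane, CC1(C)OBOC1(C)C; sodium perborate, [Na+].[Na+].O[B-]1(O)OO[B-](O)(O)OO1
Why: Metal-catalysed anti-Markovnikov hydroboration should place boron on the terminal CH2 and leave the hindered, chelated aryl ketone untouched, and near-neutral perborate oxidation of the C–B bond avoids a Dakin oxidation; the new C3 centre is racemic and is erased in step 6.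

Step 5
Reactants: 7 1-[6-hydroxy-3-(hydroxymethyl)-4-(methoxymethoxy)-2,2-dimethyl-2,3-dihydro-1-benzofuran-7-yl]ethan-1-one
Product: 8 1-[6-hydroxy-3-(iodomethyl)-4-(methoxymethoxy)-2,2-dimethyl-2,3-dihydro-1-benzofuran-7-yl]ethan-1-one (racemic)
Conditions: I2, PPh3, imidazole, CH2Cl2, 0 °C to rt
Reagents that add atoms: iodine, II
Why: Appel iodination by SN2 displacement at the primary carbinol carbon; the chelated phenol, the ketone and the MOM ether should not react under these buffered conditions.

Step 6
Reactants: 8 1-[6-hydroxy-3-(iodomethyl)-4-(methoxymethoxy)-2,2-dimethyl-2,3-dihydro-1-benzofuran-7-yl]ethan-1-one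
Product: 9 1-[7-hydroxy-5-(methoxymethoxy)-2,2-dimethyl-3,4-dihydro-2H-chromen-8-yl]ethan-1-one
Conditions: Bu3SnH (1.3 equiv), AIBN (0.2 equiv), syringe pump over 10 h, PhMe (3 mM), 110 °C
Reagents that add atoms: none
Why: Bu3Sn• abstracts iodine to give the primary (dihydrobenzofuran-3-yl)methyl radical, which attacks the ipso carbon C3a (3-exo-trig) to form a spiro[2.5]octadienyl radical and then cleaves the old C3–C3a bond, so the aryl carbon moves from the ring CH to the exocyclic CH2 and the five-membered ring becomes the six-membered chroman, whose secondary C3 radical is reduced by the stannane. The closest known reaction type is the neophyl rearrangement, as in the 6-endo products that arise from 5-exo (dihydrobenzofuranyl)methyl and indanylmethyl radicals at low stannane concentration. No ring is closed permanently: the only closure is the transient 3-exo-trig cyclopropane, and the net change is a one-carbon ring expansion. No stereocentre is formed, and the racemic C3 centre of 8 becomes a CH2 group. The step needs rearrangement to outrun hydrogen transfer to the primary radical; slow stannane addition at 110 °C keeps its concentration low, and the substrate helps because the spiro radical carries its spin on the three oxygen-bearing ring carbons and the shift turns a primary into a secondary radical with release of five-ring strain.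

Step 7
Reactants: 9 1-[7-hydroxy-5-(methoxymethoxy)-2,2-dimethyl-3,4-dihydro-2H-chromen-8-yl]ethan-1-one
Product: 11 9-iodo-5-(methoxymethoxy)-2,2-dimethyl-3,4-dihydro-2H,10H-pyrano[2,3-f]chromen-10-one (a 3-iodochromone whose C5–C6 bond carries the dimethyldihydropyran ring), via enaminone 10 (not isolated)
Conditions: DMF-DMA, PhMe, 95 °C; concentrate; then I2, pyridine, CHCl3, rt
Reagents that add atoms: N,N-dimethylformamide dimethyl acetal, COC(OC)N(C)C; iodine, II
Why: Condensation of the methyl ketone with the amide acetal gives the enaminone; α-iodination, 6-endo attack of the ortho phenol on the iminium carbon and loss of dimethylamine then give the 3-iodochromone (enaminone iodocyclisation).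

Step 8
Reactants: 12 2-bromo-5-methoxyphenol
Product: 13 1-bromo-4-methoxy-2-(methoxymethoxy)benzene
Conditions: MOMCl, i-Pr2NEt, CH2Cl2, 0 °C to rt
Reagents that add atoms: chloromethyl methyl ether, COCCl
Why: Routine O-alkylation of the phenol masks the future 2'-OH as an acetal that survives borylation, coupling and transfer hydrogenation.

Step 9
Reactants: 13 1-bromo-4-methoxy-2-(methoxymethoxy)benzene
Product: 14 2-[4-methoxy-2-(methoxymethoxy)phenyl]-4,4,5,5-tetramethyl-1,3,2-dioxaborolane
Conditions: B2pin2, Pd(dppf)Cl2 (3 mol %), KOAc, 1,4-dioxane, 90 °C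
Reagents that add atoms: bis(pinacolato)diboron, CC1(C)OB(OC1(C)C)B1OC(C)(C)C(C)(C)O1
Why: Miyaura borylation of the aryl bromide; the weak acetate base should prevent a second coupling of the boronate.

Step 10
Reactants: 11 9-iodo-5-(methoxymethoxy)-2,2-dimethyl-3,4-dihydro-2H,10H-pyrano[2,3-f]chromen-10-one; 14 2-[4-methoxy-2-(methoxymethoxy)phenyl]-4,4,5,5-tetramethyl-1,3,2-dioxaborolane
Product: 15 9-[4-methoxy-2-(methoxymethoxy)phenyl]-5-(methoxymethoxy)-2,2-dimethyl-3,4-dihydro-2H,10H-pyrano[2,3-f]chromen-10-one (an isoflavone with 7-OMOM, 2'-OMOM, 4'-OMe and the pyran ring on C5–C6)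
Conditions: Pd(PPh3)4 (5 mol %), 2 M aq. Na2CO3, DME, 80 °C
Reagents that add atoms: none
Why: Suzuki–Miyaura coupling of a 3-iodochromone with an arylboronate is the standard route to isoflavones, and the carbonate base should be mild enough to leave the pyranone ring closed.

Step 11
Reactants: 15 9-[4-methoxy-2-(methoxymethoxy)phenyl]-5-(methoxymethoxy)-2,2-dimethyl-3,4-dihydro-2H,10H-pyrano[2,3-f]chromen-10-one
Product: 17 (9S,10S)-9-[4-methoxy-2-(methoxymethoxy)phenyl]-5-(methoxymethoxy)-2,2-dimethyl-3,4,9,10-tetrahydro-2H,8H-pyrano[2,3-f]chromen-10-ol (the cis-(3S,4S)-isoflavan-4-ol), via isoflavanone 16 (not isolated)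
Conditions: RuCl[(S,S)-TsDPEN](p-cymene) (5 mol %), HCO2H/Et3N (5:2), EtOAc, 45 °C
Reagents that add atoms: none
Why: Asymmetric transfer hydrogenation with dynamic kinetic resolution: conjugate reduction gives the isoflavanone, whose C3 epimerises under the amine, and the (S,S) catalyst (aryl ketone model, S,S gives the S carbinol) should reduce the (3S)-ketone faster with hydride anti to the 3-aryl group, setting both centres as cis-(3S,4S).

Step 12
Reactants: 17 (9S,10S)-9-[4-methoxy-2-(methoxymethoxy)phenyl]-5-(methoxymethoxy)-2,2-dimethyl-3,4,9,10-tetrahydro-2H,8H-pyrano[2,3-f]chromen-10-ol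
Product: 19 (6aS,11aS)-3-hydroxy-9-methoxypterocarpan carrying a 2,2-dimethyl-3,4-dihydro-2H-pyran ring fused at C1 (O) and C2 (CH2), via triol 18 (not isolated)
Conditions: conc. HCl, MeOH/THF, 50 °C
Reagents that add atoms: none
Why: Acetal methanolysis frees both phenols, the benzylic C4–OH ionises to a cation stabilised by the three ring-A oxygens, and 5-exo attack of the 2'-OH closes the dihydrobenzofuran ring; only the cis ring fusion is accessible, so the retained C6a (S) centre dictates C11a (S).

Compound list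
1 | 2,4,6-trihydroxyacetophenone | CC(=O)c1c(O)cc(O)cc1O | starting material
2 | 1-[2,6-dihydroxy-4-(methoxymethoxy)phenyl]ethan-1-one | CC(=O)c1c(O)cc(OCOC)cc1O | intermediate
3 | 1-[2,6-dihydroxy-3-iodo-4-(methoxymethoxy)phenyl]ethan-1-one | CC(=O)c1c(O)cc(OCOC)c(I)c1O | intermediate
4 | 3-methylbuta-1,2-diene | CC(C)=C=C | starting material
5 | 1-[6-hydroxy-4-(methoxymethoxy)-2,2-dimethyl-3-methylidene-2,3-dihydro-1-benzofuran-7-yl]ethan-1-one | CC(=O)c1c(O)cc(OCOC)c2C(=C)C(C)(C)Oc12 | intermediate
6 | 1-[6-hydroxy-4-(methoxymethoxy)-2,2-dimethyl-3-[(4,4,5,5-tetramethyl-1,3,2-dioxaborolan-2-yl)methyl]-2,3-dihydro-1-benzofuran-7-yl]ethan-1-one (racemic) | CC(=O)c1c(O)cc(OCOC)c2C(CB3OC(C)(C)C(C)(C)O3)C(C)(C)Oc12 | intermediate (not isolated)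
7 | 1-[6-hydroxy-3-(hydroxymethyl)-4-(methoxymethoxy)-2,2-dimethyl-2,3-dihydro-1-benzofuran-7-yl]ethan-1-one (racemic) | CC(=O)c1c(O)cc(OCOC)c2C(CO)C(C)(C)Oc12 | intermediate
8 | 1-[6-hydroxy-3-(iodomethyl)-4-(methoxymethoxy)-2,2-dimethyl-2,3-dihydro-1-benzofuran-7-yl]ethan-1-one (racemic) | CC(=O)c1c(O)cc(OCOC)c2C(CI)C(C)(C)Oc12 | intermediate
9 | 1-[7-hydroxy-5-(methoxymethoxy)-2,2-dimethyl-3,4-dihydro-2H-chromen-8-yl]ethan-1-one | CC(=O)c1c(O)cc(OCOC)c2CCC(C)(C)Oc12 | intermediate
10 | (E)-3-(dimethylamino)-1-[7-hydroxy-5-(methoxymethoxy)-2,2-dimethyl-3,4-dihydro-2H-chromen-8-yl]prop-2-en-1-one | CN(C)/C=C/C(=O)c1c(O)cc(OCOC)c2CCC(C)(C)Oc12 | intermediate (not isolated)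
11 | 9-iodo-5-(methoxymethoxy)-2,2-dimethyl-3,4-dihydro-2H,10H-pyrano[2,3-f]chromen-10-one | O=C1C(I)=COc2cc(OCOC)c3CCC(C)(C)Oc3c12 | intermediate
12 | 2-bromo-5-methoxyphenol | COc1ccc(Br)c(O)c1 | starting material
13 | 1-bromo-4-methoxy-2-(methoxymethoxy)benzene | COCOc1cc(OC)ccc1Br | intermediate
14 | 2-[4-methoxy-2-(methoxymethoxy)phenyl]-4,4,5,5-tetramethyl-1,3,2-dioxaborolane | COCOc1cc(OC)ccc1B1OC(C)(C)C(C)(C)O1 | intermediate
15 | 9-[4-methoxy-2-(methoxymethoxy)phenyl]-5-(methoxymethoxy)-2,2-dimethyl-3,4-dihydro-2H,10H-pyrano[2,3-f]chromen-10-one | O=C1C(c4ccc(OC)cc4OCOC)=COc2cc(OCOC)c3CCC(C)(C)Oc3c12 | intermediate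
16 | 9-[4-methoxy-2-(methoxymethoxy)phenyl]-5-(methoxymethoxy)-2,2-dimethyl-3,4,8,9-tetrahydro-2H,10H-pyrano[2,3-f]chromen-10-one (isoflavanone, C9 configurationally labile) | O=C1C(c4ccc(OC)cc4OCOC)COc2cc(OCOC)c3CCC(C)(C)Oc3c12 | intermediate (not isolated)
17 | (9S,10S)-9-[4-methoxy-2-(methoxymethoxy)phenyl]-5-(methoxymethoxy)-2,2-dimethyl-3,4,9,10-tetrahydro-2H,8H-pyrano[2,3-f]chromen-10-ol | O[C@H]1[C@@H](c4ccc(OC)cc4OCOC)COc2cc(OCOC)c3CCC(C)(C)Oc3c12 | intermediate
18 | (9S,10S)-9-(2-hydroxy-4-methoxyphenyl)-2,2-dimethyl-3,4,9,10-tetrahydro-2H,8H-pyrano[2,3-f]chromene-5,10-diol | O[C@H]1[C@@H](c4ccc(OC)cc4O)COc2cc(O)c3CCC(C)(C)Oc3c12 | intermediate (not isolated)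
19 | (6aS,11aS)-3-hydroxy-9-methoxypterocarpan with a 2,2-dimethyl-3,4-dihydro-2H-pyran ring fused at C1 (O) and C2 (CH2) | COc1ccc2c(c1)O[C@@H]1c3c(cc(O)c4c3OC(C)(C)CC4)OC[C@H]21 | target

Total step count: 12. Longest linear sequence: 10 (steps 1–7 and 10–12).

Steps most likely to fail

Step 6. Hydrogen transfer from the stannane to the primary radical may outrun the 1,2-aryl shift, so that the unrearranged 3-methyl dihydrobenzofuran accumulates. The fallback sets out from 8 and uses a cationic aryl shift instead. Silver-assisted ionisation of the primary iodide (AgOTf, 2,6-lutidine, CH2Cl2, 0 °C) with participation of the electron-rich arene (phenonium ion) and loss of the benzylic proton should give the ring-expanded 1-[7-hydroxy-5-(methoxymethoxy)-2,2-dimethyl-2H-chromen-8-yl]ethan-1-one F1. Hydrogenation of its styrene-type double bond (H2, Pd/C, EtOAc) returns to the route at 9.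

Step 4. The hindered 1,1-disubstituted alkene may be hydroborated slowly, and the aryl ketone may be reduced in competition. The fallback sets out from 2 and also avoids steps 2 and 3. Mono-alkylation of one of the two equivalent phenols with (E)-4-chloro-3-methylbut-2-en-1-yl acetate (K2CO3, NaI, DMF, 50 °C) gives (E)-4-[2-acetyl-3-hydroxy-5-(methoxymethoxy)phenoxy]-3-methylbut-2-en-1-yl acetate F2. Aromatic Claisen rearrangement (N,N-diethylaniline, 180 °C) to the only free ortho carbon gives 2-[3-acetyl-2,4-dihydroxy-6-(methoxymethoxy)phenyl]-3-methylbut-3-en-1-yl acetate F3. Gold(I)-catalysed Markovnikov addition of the neighbouring phenol to the isopropenyl group (Ph3PAuCl/AgOTf, PhMe, 60 °C) closes [7-acetyl-6-hydroxy-4-(methoxymethoxy)-2,2-dimethyl-2,3-dihydro-1-benzofuran-3-yl]methyl acetate F4. Methanolysis of the acetate (K2CO3, MeOH) returns to the route at 7.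

Step 11. Conjugate reduction of the hindered 5-alkoxy isoflavone may stall, or epimerisation at C3 may be slow relative to ketone reduction, which would erode the enantiomeric and cis/trans purity. The fallback sets out from 15 and separates the two reductions. Hydrogenation of the C2=C3 bond alone (H2, Pd/C, EtOAc) gives the isoflavanone 16, now isolated. Asymmetric pressure hydrogenation under base with dynamic kinetic resolution (RuCl2(xyl-BINAP)(DAIPEN), t-BuOK, i-PrOH, H2; catalyst antipode chosen for the 4S alcohol) returns to the route at 17. This fallback makes no compound outside the list (F0).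

Further compounds
F1 | step 6 | 1-[7-hydroxy-5-(methoxymethoxy)-2,2-dimethyl-2H-chromen-8-yl]ethan-1-one | CC(=O)c1c(O)cc(OCOC)c2C=CC(C)(C)Oc12
F2 | step 4 | (E)-4-[2-acetyl-3-hydroxy-5-(methoxymethoxy)phenoxy]-3-methylbut-2-en-1-yl acetate | CC(=O)c1c(O)cc(OCOC)cc1OC/C(C)=C/COC(C)=O
F3 | step 4 | 2-[3-acetyl-2,4-dihydroxy-6-(methoxymethoxy)phenyl]-3-methylbut-3-en-1-yl acetate (racemic) | CC(=O)c1c(O)cc(OCOC)c(C(COC(C)=O)C(C)=C)c1O
F4 | step 4 | [7-acetyl-6-hydroxy-4-(methoxymethoxy)-2,2-dimethyl-2,3-dihydro-1-benzofuran-3-yl]methyl acetate (racemic) | CC(=O)c1c(O)cc(OCOC)c2C(COC(C)=O)C(C)(C)Oc12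
F0 | step 11 | none | none
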